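**Retrosynthetic overview**

1. Target 14 comes from flavonol 13 by hydrogenolysis of four benzyl ethers; the methyl ethers at C6 and C8 are carried from the start, and the target has no stereocentre.
2. The route rests on ring C, the 3-hydroxy-4-pyranone made of O1, C2, C3(–OH) and C4(=O) on the C4a–C8a edge of ring A. It is opened across O1–C2 and C3–O to 2'-hydroxychalcone 10, whose α-carbon is C3 and whose β-carbon is C2.
3. Chalcone 10 comes from a Claisen–Schmidt condensation (Cα=Cβ) of acetophenone 8 (ring A) with aldehyde 9 (ring B).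
4. Ring A of 8 comes from syringol 1: its MeO–C–O–C–OMe triad becomes C6–C7–C8, the oxygens of C5 and O1 enter through dibromide 3 and the symmetric resorcinol 5, and the acetyl carbon (C4) is placed between them.
5. Rings A and B are bought as benzenes; ring C is the only ring formed, in step 8.

Key step: step 8

Remark: 3,4-bis(benzyloxy)benzaldehyde is taken as a catalogue compound.

**Route**

Step 1
Reactants: 1 2,6-dimethoxyphenol (syringol)
Product: 2 2-(benzyloxy)-1,3-dimethoxybenzene
Conditions: BnBr, K2CO3, DMF, 60 °C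
Reagents that add atoms: benzyl bromide BrCc1ccccc1
Why: Williamson ether synthesis on the potassium phenoxide; capping the phenol leaves the two methoxy groups to steer the bromination that follows.

Step 2
Reactants: 2 2-(benzyloxy)-1,3-dimethoxybenzene
Product: 3 3-(benzyloxy)-1,5-dibromo-2,4-dimethoxybenzene
Conditions: NBS (2.2 equiv), MeCN, dark, 0 °C to 40 °C
Reagents that add atoms: N-bromosuccinimide O=C1CCC(=O)N1Br
Why: Electrophilic aromatic bromination, in which each bromine should enter ortho to one methoxy group and para to the other, the remaining position being meta to both methoxy groups and para only to the doubly flanked, twisted benzyloxy oxygen.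

Step 3
Reactants: 3 3-(benzyloxy)-1,5-dibromo-2,4-dimethoxybenzene
Product: 4 2,2'-[5-(benzyloxy)-4,6-dimethoxy-1,3-phenylene]bis(4,4,5,5-tetramethyl-1,3,2-dioxaborolane)
Conditions: B2pin2 (2.6 equiv), Pd(dppf)Cl2 (5 mol %), KOAc, 1,4-dioxane, 90 °C
Reagents that add atoms: bis(pinacolato)diboron CC1(C)OB(OC1(C)C)B1OC(C)(C)C(C)(C)O1
Why: Twofold Miyaura borylation, by oxidative addition of each C–Br bond to zerovalent palladium, acetate-assisted transmetalation from B2pin2 and reductive elimination, which tolerates the single ortho methoxy group beside each bromide.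

Step 4
Reactants: 4 2,2'-[5-(benzyloxy)-4,6-dimethoxy-1,3-phenylene]bis(4,4,5,5-tetramethyl-1,3,2-dioxaborolane)
Product: 5 5-(benzyloxy)-4,6-dimethoxybenzene-1,3-diol
Conditions: 30% aq H2O2, NaOH, THF/H2O, argon, 0 °C; then aq HCl
Reagents that add atoms: hydrogen peroxide OO
Why: Boronate oxidation, in which hydroperoxide adds to each boron, the aryl group migrates from boron to oxygen and the borate esters are hydrolysed to the two phenols.

Step 5
Reactants: 5 5-(benzyloxy)-4,6-dimethoxybenzene-1,3-diol
Product: 7 1-[4-(benzyloxy)-2,6-dihydroxy-3,5-dimethoxyphenyl]ethan-1-one, via ketiminium chloride 6 (not isolated)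
Conditions: MeCN, ZnCl2, HCl (g), Et2O, 0 °C; then H2O, 90 °C
Reagents that add atoms: acetonitrile CC#N; water O
Why: Houben–Hoesch acylation, in which the ZnCl2/HCl-activated nitrile attacks the only free ring carbon (ortho to both hydroxyls, para to the benzyloxy oxygen) and hot water hydrolyses ketiminium salt 6 to the ketone, while cold ethereal HCl should leave the benzyl ether in place.

Step 6
Reactants: 7 1-[4-(benzyloxy)-2,6-dihydroxy-3,5-dimethoxyphenyl]ethan-1-one
Product: 8 1-[2,4-bis(benzyloxy)-6-hydroxy-3,5-dimethoxyphenyl]ethan-1-one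
Conditions: BnBr (1.05 equiv), K2CO3, acetone, reflux
Reagents that add atoms: benzyl bromide BrCc1ccccc1
Why: Williamson etherification, in which the two hydroxyls of 7 are related by the mirror plane through C1 and C4 so either gives the same monoether, and the hydroxyl that remains is held in a hydrogen bond to the carbonyl and should react much more slowly with the limited BnBr.

Step 7
Reactants: 8 1-[2,4-bis(benzyloxy)-6-hydroxy-3,5-dimethoxyphenyl]ethan-1-one; 9 3,4-bis(benzyloxy)benzaldehyde
Product: 10 (2E)-1-[2,4-bis(benzyloxy)-6-hydroxy-3,5-dimethoxyphenyl]-3-[3,4-bis(benzyloxy)phenyl]prop-2-en-1-one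
Conditions: KOH (50% aq), EtOH/THF, rt; then aq HCl
Reagents that add atoms: none
Why: Claisen–Schmidt condensation, in which the ketone enolate adds to the non-enolisable aldehyde and the aldol loses water by E1cB to the conjugated enone in its thermodynamically favoured E geometry.

Step 8
Reactants: 10 (2E)-1-[2,4-bis(benzyloxy)-6-hydroxy-3,5-dimethoxyphenyl]-3-[3,4-bis(benzyloxy)phenyl]prop-2-en-1-one
Product: 13 5,7-bis(benzyloxy)-2-[3,4-bis(benzyloxy)phenyl]-3-hydroxy-6,8-dimethoxy-4H-chromen-4-one, via trans-chalcone epoxide 11 (not isolated), via trans-3-hydroxyflavanone 12 (not isolated)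
Conditions: 30% aq H2O2, NaOH, MeOH/THF, 0 °C to rt; then aq HCl
Reagents that add atoms: hydrogen peroxide OO
Why: Algar–Flynn–Oyamada oxidation: hydroperoxide anion adds to the β-carbon of the enone and the enolate displaces hydroxide from the O–O bond (Weitz–Scheffer epoxidation) to give trans-epoxide 11, which the 2'-phenoxide opens at the β-carbon with inversion to give trans-3-hydroxyflavanone 12; direct oxa-Michael addition of the phenoxide with hydroxylation of the resulting enolate by H2O2 would arrive at the same 12. Ring C is thereby closed in the 6-endo mode through the new O1–C2 bond, and the peroxide oxygen left on the α-carbon is the C3 hydroxyl. Enolisation of 12 and oxidation by the excess alkaline peroxide, followed by tautomerisation, should give the aromatic 3-hydroxy-4-pyranone, so the two stereocentres of 11 and 12 are erased and none remains to be controlled. The closest known reaction type is the conversion of 2'-hydroxy-6'-alkoxychalcones carrying a 4-alkoxy group on ring B into 5-alkoxyflavonols with NaOH/H2O2. The selectivity required is attack at the β-carbon (six-membered ring) over 5-exo attack at the α-carbon (benzofuranone, then aurone), which the 6'-benzyloxy group encourages by twisting the carbonyl out of the plane of ring A; the 4-benzyloxy group of ring B, conjugated with the β-carbon, weakens the benzylic Cβ–O bond of 11 and so steers the phenoxide to that carbon. Every carbon of ring A is already substituted and the benzyl and methyl ethers are inert to cold alkaline peroxide, so no other site should be touched.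

Step 9
Reactants: 13 5,7-bis(benzyloxy)-2-[3,4-bis(benzyloxy)phenyl]-3-hydroxy-6,8-dimethoxy-4H-chromen-4-one
Product: 14 2-(3,4-dihydroxyphenyl)-3,5,7-trihydroxy-6,8-dimethoxy-4H-chromen-4-one (3,5,7,3',4'-pentahydroxy-6,8-dimethoxyflavone)
Conditions: H2 (1 atm), 10% Pd/C, THF/MeOH, rt
Reagents that add atoms: none
Why: Catalytic hydrogenolysis of the four benzylic C–O bonds, under which the methyl ethers, the conjugated C2=C3 bond of the hydroxypyranone and the carbonyl should not be reduced.

**Compound list**

1 | 2,6-dimethoxyphenol (syringol) | COc1cccc(OC)c1O | starting material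
2 | 2-(benzyloxy)-1,3-dimethoxybenzene | COc1cccc(OC)c1OCc1ccccc1 | intermediate
3 | 3-(benzyloxy)-1,5-dibromo-2,4-dimethoxybenzene | COc1c(Br)cc(Br)c(OC)c1OCc1ccccc1 | intermediate
4 | 2,2'-[5-(benzyloxy)-4,6-dimethoxy-1,3-phenylene]bis(4,4,5,5-tetramethyl-1,3,2-dioxaborolane) | COc1c(B2OC(C)(C)C(C)(C)O2)cc(B2OC(C)(C)C(C)(C)O2)c(OC)c1OCc1ccccc1 | intermediate
5 | 5-(benzyloxy)-4,6-dimethoxybenzene-1,3-diol | COc1c(O)cc(O)c(OC)c1OCc1ccccc1 | intermediate
6 | 1-[4-(benzyloxy)-2,6-dihydroxy-3,5-dimethoxyphenyl]ethan-1-iminium chloride | CC(=[NH2+])c1c(O)c(OC)c(OCc2ccccc2)c(OC)c1O.[Cl-] | intermediate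
7 | 1-[4-(benzyloxy)-2,6-dihydroxy-3,5-dimethoxyphenyl]ethan-1-one | CC(=O)c1c(O)c(OC)c(OCc2ccccc2)c(OC)c1O | intermediate
8 | 1-[2,4-bis(benzyloxy)-6-hydroxy-3,5-dimethoxyphenyl]ethan-1-one | CC(=O)c1c(O)c(OC)c(OCc2ccccc2)c(OC)c1OCc1ccccc1 | intermediate
9 | 3,4-bis(benzyloxy)benzaldehyde | O=Cc1ccc(OCc2ccccc2)c(OCc2ccccc2)c1 | starting material
10 | (2E)-1-[2,4-bis(benzyloxy)-6-hydroxy-3,5-dimethoxyphenyl]-3-[3,4-bis(benzyloxy)phenyl]prop-2-en-1-one | O=C(/C=C/c1ccc(OCc2ccccc2)c(OCc2ccccc2)c1)c1c(O)c(OC)c(OCc2ccccc2)c(OC)c1OCc1ccccc1 | intermediate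
11 | racemic trans-epoxide of 10, [(2R*,3S*)-3-[3,4-bis(benzyloxy)phenyl]oxiran-2-yl][2,4-bis(benzyloxy)-6-hydroxy-3,5-dimethoxyphenyl]methanone (one enantiomer drawn) | O=C([C@@H]1O[C@H]1c1ccc(OCc2ccccc2)c(OCc2ccccc2)c1)c1c(O)c(OC)c(OCc2ccccc2)c(OC)c1OCc1ccccc1 | intermediate
12 | racemic trans-(2R*,3R*)-5,7-bis(benzyloxy)-2-[3,4-bis(benzyloxy)phenyl]-3-hydroxy-6,8-dimethoxy-2,3-dihydro-4H-chromen-4-one (one enantiomer drawn) | O=C1c2c(OCc3ccccc3)c(OC)c(OCc3ccccc3)c(OC)c2O[C@H](c2ccc(OCc3ccccc3)c(OCc3ccccc3)c2)[C@H]1O | intermediate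
13 | 5,7-bis(benzyloxy)-2-[3,4-bis(benzyloxy)phenyl]-3-hydroxy-6,8-dimethoxy-4H-chromen-4-one | COc1c(OCc2ccccc2)c(OC)c2oc(-c3ccc(OCc4ccccc4)c(OCc4ccccc4)c3)c(O)c(=O)c2c1OCc1ccccc1 | intermediate
14 | 2-(3,4-dihydroxyphenyl)-3,5,7-trihydroxy-6,8-dimethoxy-4H-chromen-4-one | COc1c(O)c(OC)c2oc(-c3ccc(O)c(O)c3)c(O)c(=O)c2c1O | target

**Step count**

Total steps: 9. Longest linear sequence: 9 steps (1 to 14); aldehyde 9 enters at step 7.

**Steps most likely to fail**

Step 8. The ring closure may go to the α-carbon of epoxide 11 in the 5-exo mode and on to the benzofuranone and aurone, or the dehydrogenation of 12 may stall. The fallback separates ring closure from C3 oxygenation and sets out from chalcone 10. Catalytic I2 in DMSO at 130 °C should effect oxidative 6-endo cyclisation to the flavone 5,7-bis(benzyloxy)-2-[3,4-bis(benzyloxy)phenyl]-6,8-dimethoxy-4H-chromen-4-one F1. Dimethyldioxirane in acetone/CH2Cl2 at 0 °C should epoxidise its C2=C3 bond to the cis-fused 2,3-epoxide of that flavone F2. A trace of p-TsOH should then open the epoxide at C2, and loss of the C3 proton gives flavonol 13, where the route is rejoined.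

Step 5. The nitrilium ion may be captured on oxygen (imidate formation), attack at the doubly flanked carbon may be slow, or the benzyl group may be lost or migrate under the acid. The fallback moves benzylation behind the acylation and sets out from diol 5. Hydrogenolysis (H2, 10% Pd/C, EtOAc) should give 2,4-dimethoxybenzene-1,3,5-triol F3, handled under argon. AcOH with BF3·OEt2 at 80 °C should C-acetylate its only free ring position to 1-(2,4,6-trihydroxy-3,5-dimethoxyphenyl)ethan-1-one F4. BnBr (2.1 equiv) with K2CO3 in DMF should then etherify the unchelated 4-hydroxyl and one of the two equivalent chelated hydroxyls, rejoining the route at 8.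

Step 3. The second borylation may stall on the electron-rich, ortho-substituted ring, or protodebromination may compete. The fallback forms the C–O bonds directly and sets out from dibromide 3. Pd2(dba)3 with 2-di-tert-butylphosphino-2',4',6'-triisopropylbiphenyl and KOH in 1,4-dioxane/H2O at 100 °C should couple hydroxide at both C–Br bonds and, after acidification, give diol 5, where the route is rejoined. No compound outside the list is made (F0).

**Further compounds**

F1 | step 8 | 5,7-bis(benzyloxy)-2-[3,4-bis(benzyloxy)phenyl]-6,8-dimethoxy-4H-chromen-4-one | COc1c(OCc2ccccc2)c(OC)c2oc(-c3ccc(OCc4ccccc4)c(OCc4ccccc4)c3)cc(=O)c2c1OCc1ccccc1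
F2 | step 8 | racemic cis-fused 2,3-epoxide of F1 (2,3-epoxy-2,3-dihydroflavone, one enantiomer drawn) | O=C1c2c(OCc3ccccc3)c(OC)c(OCc3ccccc3)c(OC)c2O[C@@]3(c2ccc(OCc4ccccc4)c(OCc4ccccc4)c2)O[C@@H]13
F3 | step 5 | 2,4-dimethoxybenzene-1,3,5-triol | COc1c(O)cc(O)c(OC)c1O
F4 | step 5 | 1-(2,4,6-trihydroxy-3,5-dimethoxyphenyl)ethan-1-one | CC(=O)c1c(O)c(OC)c(O)c(OC)c1O
F0 | step 3 | none | none
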